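**Strategy.** Everything rests on building ring A last. The benzenoid ring (C4a, C5, C6, C7, C8, C8a) is annulated onto a preformed (2S)-2-aryl-2,3-dihydropyran-4-one whose C5=C6 bond becomes the C4a–C8a fusion. Visible-light Wolff rearrangement of a 6-diazoacetyl pyranone beside (triisopropylsilyloxy)acetylene, then ketene–alkyne [2+2], 4π opening and 6π closure, makes four C–C bonds in one operation and places the meta-related C5–OH and C7–OSi groups in a single orientation under neutral conditions. The feature exploited is this 1,3-dioxygenated ring A fused to pyranone ring C. The precursor carries the MOM-protected 2′-prenylcatechol B ring at C2 (S, set by Brown allylboration) and C(=O)CHN2 at C6.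

Key step: step 12

Remark 1: the stereocentre of the target is read from the SMILES as (2S) (priorities O1 > C1′ > C3 > H). Ar below means 3,4-bis(methoxymethoxy)-2-(3-methylbut-2-en-1-yl)phenyl.

Remark 2: (triisopropylsilyloxy)acetylene is assumed not to be purchasable and is made in step 11. Organometallic species made by one reagent and consumed by the next are numbered as non-isolated intermediates; adducts that only await aqueous work-up are not.

Step 1
Reactants: 1 4-bromocatechol
Product: 2 4-bromo-1,2-bis(methoxymethoxy)benzene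
Conditions: NaH (2.4 equiv), MOMCl (2.4 equiv), THF–DMF, 0 °C → rt
Reagents that add atoms: chloromethyl methyl ether (MOMCl), COCCl
Why: Double Williamson-type O-alkylation of the catechol dianion (acetal formation) should be clean, and MOM is chosen because it directs the metalation of step 2 and tolerates every later base, borane, Pd, light and fluoride step.

Step 2
Reactants: 2 4-bromo-1,2-bis(methoxymethoxy)benzene; 3 prenyl bromide
Product: 6 1-bromo-3,4-bis(methoxymethoxy)-2-(3-methylbut-2-en-1-yl)benzene, via aryllithium 4 (not isolated), via arylcopper 5 (not isolated)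
Conditions: LDA (1.1 equiv), THF, −78 °C; CuBr·SMe2 (1.1 equiv), −78 °C; 3 (1.3 equiv), −78 → 0 °C
Reagents that add atoms: none
Why: Directed ortho-metalation removes the C–H flanked by OMOM and Br (the most acidic site, and an amide base cannot exchange bromine), and the derived arylcopper resists aryne formation and alkylates prenyl bromide at its primary carbon (SN2), giving the linear prenyl group.

Step 3
Reactants: 6 1-bromo-3,4-bis(methoxymethoxy)-2-(3-methylbut-2-en-1-yl)benzene
Product: 8 3,4-bis(methoxymethoxy)-2-(3-methylbut-2-en-1-yl)benzaldehyde, via aryllithium 7 (not isolated)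
Conditions: n-BuLi (1.05 equiv), THF, −78 °C; DMF (3 equiv), −78 → 0 °C; H2O
Reagents that add atoms: N,N-dimethylformamide, CN(C)C=O
Why: Bromine–lithium exchange outruns deprotonation at −78 °C and the aryllithium is formylated by DMF (Bouveault formylation).

Step 4
Reactants: 8 3,4-bis(methoxymethoxy)-2-(3-methylbut-2-en-1-yl)benzaldehyde
Product: 9 (1S)-1-Ar-but-3-en-1-ol
Conditions: dIpc2B(allyl) [(+)-α-pinene series, 1.3 equiv], Et2O, −78 °C; then aq. NaOH, H2O2, 0 °C → rt
Reagents that add atoms: B-allyldiisopinocampheylborane of the (+)-α-pinene series, C=CCB([C@@H]1C[C@@H]2C[C@H]([C@H]1C)C2(C)C)[C@@H]1C[C@@H]2C[C@H]([C@H]1C)C2(C)C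
Why: Brown asymmetric allylboration through a closed chair transition state, in which the isopinocampheyl groups of this reagent series direct allyl to the Si face of aryl aldehydes, should set the (S)-carbinol, and the weakly Lewis acidic borane is preferred to a Lewis-acid-catalysed aldol, which could trigger carbonyl-ene cyclisation onto the ortho-prenyl group.

Step 5
Reactants: 9 (1S)-1-Ar-but-3-en-1-ol
Product: 10 triethyl{[(1S)-1-Ar-but-3-en-1-yl]oxy}silane
Conditions: TESCl (1.3 equiv), imidazole (2 equiv), CH2Cl2, 0 °C → rt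
Reagents that add atoms: chlorotriethylsilane, CC[Si](Cl)(CC)CC
Why: Standard silylation of a secondary alcohol; TES withstands the Wacker and enolate steps yet is lost under the mild acid of step 8.

Step 6
Reactants: 10 triethyl{[(1S)-1-Ar-but-3-en-1-yl]oxy}silane
Product: 11 (4S)-4-Ar-4-(triethylsilyloxy)butan-2-one
Conditions: PdCl2 (10 mol %), CuCl (1.0 equiv), O2 (1 atm), DMF–H2O (7:1), rt
Reagents that add atoms: water, O
Why: Tsuji–Wacker oxidation (Markovnikov hydroxypalladation) is selective for the terminal monosubstituted alkene and should leave the trisubstituted prenyl alkene and the stereocentre untouched.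

Step 7
Reactants: 11 (4S)-4-Ar-4-(triethylsilyloxy)butan-2-one; 12 diallyl oxalate
Product: 14 allyl (6S)-6-Ar-2,4-dioxo-6-(triethylsilyloxy)hexanoate, via lithium enolate 13 (not isolated)
Conditions: LiHMDS (1.1 equiv), THF, −78 °C; 12 (1.5 equiv), −78 → 0 °C; AcOH, 0 °C
Reagents that add atoms: none
Why: Kinetic deprotonation at the methyl group followed by crossed Claisen condensation with a non-enolisable, strongly electrophilic oxalate should give the diketo ester, which is held as its chelated enolate so that β-elimination of the silyloxy group is not an issue.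

Step 8
Reactants: 14 allyl (6S)-6-Ar-2,4-dioxo-6-(triethylsilyloxy)hexanoate
Product: 16 allyl (2S)-2-Ar-4-oxo-3,4-dihydro-2H-pyran-6-carboxylate, via hemiketal 15 (not isolated)
Conditions: p-TsOH·H2O (0.2 equiv), CH2Cl2, 0 °C → rt
Reagents that add atoms: none
Why: Acid-catalysed cyclodehydration: the TES ether is cleaved, the hydroxyl adds to the α-keto ester carbonyl to give the six-membered hemiketal and water is lost through the enol of the C4 ketone; the C2–O bond is never broken so the configuration is kept, and aryl MOM ethers should tolerate catalytic acid in a non-nucleophilic solvent.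

Step 9
Reactants: 16 allyl (2S)-2-Ar-4-oxo-3,4-dihydro-2H-pyran-6-carboxylate
Product: 17 (2S)-2-Ar-4-oxo-3,4-dihydro-2H-pyran-6-carboxylic acid
Conditions: Pd(PPh3)4 (3 mol %), sodium p-toluenesulfinate (1.2 equiv), THF–MeOH, rt; cold dil. HCl to pH 3
Reagents that add atoms: none
Why: Tsuji–Trost deallylation (Pd(0) ionises the allyl ester and the soft sulfinate traps the π-allyl complex) frees the acid without hydroxide, which could open the pyranone by retro-oxa-Michael reaction and racemise C2.

Step 10
Reactants: 17 (2S)-2-Ar-4-oxo-3,4-dihydro-2H-pyran-6-carboxylic acid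
Product: 19 (2S)-2-Ar-6-(2-diazoacetyl)-2,3-dihydro-4H-pyran-4-one, via mixed anhydride 18 (not isolated)
Conditions: i-BuOCOCl (1.05 equiv), N-methylmorpholine (1.1 equiv), THF, −20 °C; CH2N2 (ca. 3 equiv, Et2O), −20 → 0 °C, dark
Reagents that add atoms: diazomethane, C=[N+]=[N-]
Why: Arndt–Eistert-type acylation of diazomethane by a mixed carbonic anhydride at low temperature should give the diazo ketone, because the trisubstituted, oxygen-donor-substituted C5=C6 bond is a poor dipolarophile and no strong acid or base is present.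

Step 11
Reactants: 20 acetylene
Product: 23 (triisopropylsilyloxy)acetylene, via lithium acetylide 21 (not isolated), via lithium ethynolate 22 (not isolated)
Conditions: acetylene (excess), n-BuLi (1.0 equiv), THF, −78 °C; LiOOt-Bu (1.1 equiv, from t-BuOOH and LiHMDS, THF, −78 °C), −78 → −20 °C; TIPSOTf (1.1 equiv), −78 → 0 °C; pentane/aq. NaHCO3, distillation
Reagents that add atoms: tert-butyl hydroperoxide, CC(C)(C)OO; triisopropylsilyl trifluoromethanesulfonate, CC(C)[Si](OS(=O)(=O)C(F)(F)F)(C(C)C)C(C)C
Why: Electrophilic oxygenation of a lithium acetylide by lithium tert-butyl peroxide (ynolate formation) followed by O-silylation of the ynolate with a bulky silyl triflate, which reacts at oxygen where small silyl groups would give silylketenes.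

Step 12
Reactants: 19 (2S)-2-Ar-6-(2-diazoacetyl)-2,3-dihydro-4H-pyran-4-one; 23 (triisopropylsilyloxy)acetylene
Product: 27 (2S)-5-hydroxy-3′,4′-bis(methoxymethoxy)-2′-(3-methylbut-2-en-1-yl)-7-(triisopropylsilyloxy)flavanone, via vinylketene 24 (not isolated), via cyclobutenone 25 (not isolated), via dienylketene 26 (not isolated)
Conditions: 23 (2.5 equiv), ClCH2CH2Cl (0.1 M, degassed), 405 nm LED, 20 °C until 19 is consumed; then 80 °C, dark
Reagents that add atoms: none
Why: Light in the long-wavelength band of the diazo ketone, where the pyranone and the product should not absorb, expels N2 with Wolff shift of pyranone C6 onto the diazo carbon to give vinylketene 24, whose ketene carbon is attacked by the nucleophilic CH terminus of the ynol ether in a polar [2+2] to give 3-siloxy-4-alkenylcyclobutenone 25; at 80 °C this opens reversibly (4π) to dienylketene 26. The closest known reaction type is the Danheiser photochemical benzannulation of α,β-unsaturated α′-diazo ketones with siloxyalkynes. Ring A, the only ring that remains, is closed by thermal 6π-electrocyclisation of 26 between the ketene carbon and pyranone C5, followed by tautomerisation of the cyclohexadienone to the phenol. No stereocentre is created, and C2 is remote from all bond formation and meets neither acid nor base. The selectivity needed is regiochemical (ketene carbon becomes C5–OH next to C4a, siloxy carbon becomes C7) and is secured by the polarisation of the ynol ether. In addition the ring holds C5–H cis and the C4 carbonyl trans to the ketenyl group, so 6π closure is possible and 2-pyranone formation is not, and the chelated 5-OH of the product is a poor trap for ketene.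

Step 13
Reactants: 27 (2S)-5-hydroxy-3′,4′-bis(methoxymethoxy)-2′-(3-methylbut-2-en-1-yl)-7-(triisopropylsilyloxy)flavanone
Product: 28 (2S)-5,7-dihydroxy-3′,4′-bis(methoxymethoxy)-2′-(3-methylbut-2-en-1-yl)flavanone
Conditions: TBAF (1.1 equiv), AcOH (1.5 equiv), THF, 0 °C
Reagents that add atoms: none
Why: Fluoride-induced cleavage of the aryl silyl ether is fast, and acetic acid buffers the phenoxide so that base-induced ring opening of the flavanone (racemisation) cannot start while the 4′-oxygen is still protected.

Step 14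
Reactants: 28 (2S)-5,7-dihydroxy-3′,4′-bis(methoxymethoxy)-2′-(3-methylbut-2-en-1-yl)flavanone
Product: 29 (2S)-5,7,3′,4′-tetrahydroxy-2′-(3-methylbut-2-en-1-yl)flavanone
Conditions: HCl (ca. 1 M) in MeOH, 40 °C, argon
Reagents that add atoms: none
Why: Acid-catalysed transacetalisation to methanol (MOM cleavage) under dilute acid and moderate temperature should free the catechol while limiting addition of the 3′-hydroxyl to the prenyl group, and dilute acid should not epimerise C2.

**Compound list**

1 | 4-bromocatechol | Oc1ccc(Br)cc1O | starting material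
2 | 4-bromo-1,2-bis(methoxymethoxy)benzene | COCOc1ccc(Br)cc1OCOC | intermediate
3 | prenyl bromide (1-bromo-3-methylbut-2-ene) | CC(C)=CCBr | starting material
4 | [6-bromo-2,3-bis(methoxymethoxy)phenyl]lithium (aryllithium, not isolated) | [Li]c1c(Br)ccc(OCOC)c1OCOC | intermediate
5 | [6-bromo-2,3-bis(methoxymethoxy)phenyl]copper (arylcopper, not isolated) | [Cu]c1c(Br)ccc(OCOC)c1OCOC | intermediate
6 | 1-bromo-3,4-bis(methoxymethoxy)-2-(3-methylbut-2-en-1-yl)benzene | CC(C)=CCc1c(Br)ccc(OCOC)c1OCOC | intermediate
7 | [3,4-bis(methoxymethoxy)-2-(3-methylbut-2-en-1-yl)phenyl]lithium (aryllithium, not isolated) | CC(C)=CCc1c([Li])ccc(OCOC)c1OCOC | intermediate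
8 | 3,4-bis(methoxymethoxy)-2-(3-methylbut-2-en-1-yl)benzaldehyde | CC(C)=CCc1c(C=O)ccc(OCOC)c1OCOC | intermediate
9 | (1S)-1-[3,4-bis(methoxymethoxy)-2-(3-methylbut-2-en-1-yl)phenyl]but-3-en-1-ol | CC(C)=CCc1c([C@@H](O)CC=C)ccc(OCOC)c1OCOC | intermediate
10 | triethyl{[(1S)-1-Ar-but-3-en-1-yl]oxy}silane | CC(C)=CCc1c([C@@H](O[Si](CC)(CC)CC)CC=C)ccc(OCOC)c1OCOC | intermediate
11 | (4S)-4-Ar-4-(triethylsilyloxy)butan-2-one | CC(C)=CCc1c([C@@H](O[Si](CC)(CC)CC)CC(C)=O)ccc(OCOC)c1OCOC | intermediate
12 | diallyl oxalate | C=CCOC(=O)C(=O)OCC=C | starting material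
13 | lithium (4S)-4-Ar-4-(triethylsilyloxy)but-1-en-2-olate (lithium enolate, not isolated) | CC(C)=CCc1c([C@@H](O[Si](CC)(CC)CC)CC(=C)O[Li])ccc(OCOC)c1OCOC | intermediate
14 | allyl (6S)-6-Ar-2,4-dioxo-6-(triethylsilyloxy)hexanoate | CC(C)=CCc1c([C@@H](O[Si](CC)(CC)CC)CC(=O)CC(=O)C(=O)OCC=C)ccc(OCOC)c1OCOC | intermediate
15 | allyl (6S)-6-Ar-2-hydroxy-4-oxotetrahydro-2H-pyran-2-carboxylate (hemiketal, both C2 epimers, not isolated) | CC(C)=CCc1c([C@@H]2CC(=O)CC(O)(C(=O)OCC=C)O2)ccc(OCOC)c1OCOC | intermediate
16 | allyl (2S)-2-Ar-4-oxo-3,4-dihydro-2H-pyran-6-carboxylate | CC(C)=CCc1c([C@@H]2CC(=O)C=C(C(=O)OCC=C)O2)ccc(OCOC)c1OCOC | intermediate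
17 | (2S)-2-Ar-4-oxo-3,4-dihydro-2H-pyran-6-carboxylic acid | CC(C)=CCc1c([C@@H]2CC(=O)C=C(C(=O)O)O2)ccc(OCOC)c1OCOC | intermediate
18 | isobutyl carbonic mixed anhydride of 17 (not isolated) | CC(C)=CCc1c([C@@H]2CC(=O)C=C(C(=O)OC(=O)OCC(C)C)O2)ccc(OCOC)c1OCOC | intermediate
19 | (2S)-2-Ar-6-(2-diazoacetyl)-2,3-dihydro-4H-pyran-4-one | CC(C)=CCc1c([C@@H]2CC(=O)C=C(C(=O)C=[N+]=[N-])O2)ccc(OCOC)c1OCOC | intermediate
20 | acetylene | C#C | starting material
21 | lithium acetylide (not isolated) | [Li]C#C | intermediate
22 | lithium ethynolate (not isolated) | [Li]OC#C | intermediate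
23 | (triisopropylsilyloxy)acetylene | C#CO[Si](C(C)C)(C(C)C)C(C)C | intermediate
24 | (2S)-2-Ar-6-(2-oxoethenyl)-2,3-dihydro-4H-pyran-4-one (vinylketene, not isolated) | CC(C)=CCc1c([C@@H]2CC(=O)C=C(C=C=O)O2)ccc(OCOC)c1OCOC | intermediate
25 | 4-[(2S)-2-Ar-4-oxo-3,4-dihydro-2H-pyran-6-yl]-3-(triisopropylsilyloxy)cyclobut-2-en-1-one (both C4 epimers, not isolated) | CC(C)=CCc1c([C@@H]2CC(=O)C=C(C3C(=O)C=C3O[Si](C(C)C)(C(C)C)C(C)C)O2)ccc(OCOC)c1OCOC | intermediate
26 | (2S)-2-Ar-6-[4-oxo-2-(triisopropylsilyloxy)buta-1,3-dien-1-yl]-2,3-dihydro-4H-pyran-4-one (dienylketene, not isolated) | CC(C)=CCc1c([C@@H]2CC(=O)C=C(C=C(O[Si](C(C)C)(C(C)C)C(C)C)C=C=O)O2)ccc(OCOC)c1OCOC | intermediate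
27 | (2S)-5-hydroxy-3′,4′-bis(methoxymethoxy)-2′-(3-methylbut-2-en-1-yl)-7-(triisopropylsilyloxy)flavanone | CC(C)=CCc1c([C@@H]2CC(=O)c3c(O)cc(O[Si](C(C)C)(C(C)C)C(C)C)cc3O2)ccc(OCOC)c1OCOC | intermediate
28 | (2S)-5,7-dihydroxy-3′,4′-bis(methoxymethoxy)-2′-(3-methylbut-2-en-1-yl)flavanone | CC(C)=CCc1c([C@@H]2CC(=O)c3c(O)cc(O)cc3O2)ccc(OCOC)c1OCOC | intermediate
29 | (2S)-2-[3,4-dihydroxy-2-(3-methylbut-2-en-1-yl)phenyl]-5,7-dihydroxy-2,3-dihydro-4H-chromen-4-one | CC(C)=CCc1c([C@@H]2CC(=O)c3c(O)cc(O)cc3O2)ccc(O)c1O | target

**Step count.** Total: 14 steps. Longest linear sequence: 13 steps (steps 1–10 and 12–14); step 11 is a one-step side branch.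

**Steps most likely to fail**

1. Step 12 (benzannulation). Light may be absorbed unproductively or the carbene diverted before the Wolff shift. The oxygen-substituted vinylketene may dimerise or acylate the product phenol faster than it meets the alkyne. Opening of the siloxycyclobutenone may stall, or the ynol ether may isomerise on heating. The fallback gives up the annulation and forms the C2–C1′ bond by known asymmetric conjugate addition. It sets out from aryl bromide 6. Bromine–lithium exchange, triisopropyl borate and mild hydrolysis should give [3,4-bis(methoxymethoxy)-2-(3-methylbut-2-en-1-yl)phenyl]boronic acid F1. Commercial 5,7-dihydroxychromone is converted with NaH/MOMCl into 5,7-bis(methoxymethoxy)chromone F2. Rhodium(I)/chiral diphosphine-catalysed 1,4-addition of F1 to F2, with the ligand antipode chosen for the 2S series, should give (2S)-5,7,3′,4′-tetrakis(methoxymethoxy)-2′-(3-methylbut-2-en-1-yl)flavanone F3. Methanolic HCl as in step 14 then rejoins the route at target 29.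

2. Step 11 (ynol ether). Monolithium acetylide may disproportionate before oxygen transfer. Silylation at carbon or a 1,3-silyl shift may lead to the silylketene. The small, hydrolytically sensitive ynol ether may be lost on isolation. The fallback replaces the silyl ynol ether by a known alkyl ynol ether. Trichloroethylene and potassium tert-butoxide give tert-butyl (E)-1,2-dichlorovinyl ether F4, and n-BuLi (2 equiv) followed by methanol gives tert-butoxyacetylene F5. The fallback sets out from diazo ketone 19, which is irradiated with F5 as in step 12; excess alkyne is removed before the thermal stage because it fragments to ketene on heating. This should give (2S)-7-tert-butoxy-5-hydroxy-3′,4′-bis(methoxymethoxy)-2′-(3-methylbut-2-en-1-yl)flavanone F6. Acid (TFA/anisole at 0 °C for the tert-butyl ether, then methanolic HCl as in step 14) rejoins the route at target 29.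

3. Step 14 (MOM removal). The liberated 3′-hydroxyl may add to the neighbouring prenyl double bond under acid (chroman formation), or that alkene may be hydrated before both acetals are gone. Slow erosion at C2 through acid-mediated ring opening is also possible. The fallback avoids Brønsted acid and reverses the order of the endgame. It sets out from 27. TMSOTf/2,2′-bipyridyl in CH2Cl2 at 0 °C converts both aryl MOM ethers into pyridinium-type acetals, which hydrolyse on addition of water to give (2S)-3′,4′,5-trihydroxy-2′-(3-methylbut-2-en-1-yl)-7-(triisopropylsilyloxy)flavanone F7. Buffered TBAF as in step 13 then rejoins the route at target 29.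

**Further compounds**

F1 | step 12 | [3,4-bis(methoxymethoxy)-2-(3-methylbut-2-en-1-yl)phenyl]boronic acid | CC(C)=CCc1c(B(O)O)ccc(OCOC)c1OCOC
F2 | step 12 | 5,7-bis(methoxymethoxy)-4H-chromen-4-one | COCOc1cc(OCOC)c2c(c1)occc2=O
F3 | step 12 | (2S)-5,7,3′,4′-tetrakis(methoxymethoxy)-2′-(3-methylbut-2-en-1-yl)flavanone | CC(C)=CCc1c([C@@H]2CC(=O)c3c(OCOC)cc(OCOC)cc3O2)ccc(OCOC)c1OCOC
F4 | step 11 | tert-butyl (E)-1,2-dichlorovinyl ether | CC(C)(C)O/C(Cl)=C\Cl
F5 | step 11 | tert-butoxyacetylene | CC(C)(C)OC#C
F6 | step 11 | (2S)-7-tert-butoxy-5-hydroxy-3′,4′-bis(methoxymethoxy)-2′-(3-methylbut-2-en-1-yl)flavanone | CC(C)=CCc1c([C@@H]2CC(=O)c3c(O)cc(OC(C)(C)C)cc3O2)ccc(OCOC)c1OCOC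
F7 | step 14 | (2S)-3′,4′,5-trihydroxy-2′-(3-methylbut-2-en-1-yl)-7-(triisopropylsilyloxy)flavanone | CC(C)=CCc1c([C@@H]2CC(=O)c3c(O)cc(O[Si](C(C)C)(C(C)C)C(C)C)cc3O2)ccc(O)c1O
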